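Ring A of unit 2 (the 8-aryloxy-7-hydroxyisoflavone half) bears four adjacent substituents: the acyl carbon C4 on C4a, O1 on C8a, the aryloxy group on C8 and OH on C7. The plan exploits this array by building ring A from acyclic pieces. C8a–C8–C7–C6 come from a 1-methoxy-1,3-bis(trimethylsilyloxy)butadiene whose C2 already holds the 4-bromophenoxy group. C5 and C4a come from a terminal ynone carrying the 4-methoxybenzyl residue. One Diels–Alder/aromatization forms C4a–C8a and C5–C6 and gives the complete deoxybenzoin; the hindered C8–O bond is made beforehand by simple SN2 chemistry. Ring C closure, borylation, Suzuki coupling to an 8-chloro-3-iodochromone and global demethylation finish the route.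

Key step: step 6

Assumption: the double-bond geometry of the enol ethers and enaminones and the configuration of the transient sp3 centres are of no consequence, since all these atoms end in aromatic rings and the target has no stereocentre; such compounds are drawn as one isomer or without descriptor.

Step 1
Reactants: 1 methyl 2-chloro-3-oxobutanoate (racemic); 2 4-bromophenol
Product: 3 methyl 2-(4-bromophenoxy)-3-oxobutanoate (racemic)
Conditions: K2CO3, acetone, 56 °C
Reagents that add atoms: none
Why: Williamson-type SN2 etherification in which the phenoxide displaces a chloride activated by two flanking carbonyl groups, a standard entry to 2-aryloxyacetoacetates and the point where the hindered C8–O bond of unit 2 is made.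

Step 2
Reactants: 3 methyl 2-(4-bromophenoxy)-3-oxobutanoate
Product: 4 methyl 2-(4-bromophenoxy)-3-(trimethylsilyloxy)but-2-enoate (E/Z mixture)
Conditions: Me3SiCl, Et3N, toluene, 20 °C
Reagents that add atoms: chlorotrimethylsilane, C[Si](C)(C)Cl
Why: O-silylation of the enolizable β-keto ester by soft enolization (amine base, silyl chloride), the usual first stage of bis(silyl enol ether) preparation, under which ester, aryl ether and aryl bromide are inert.

Step 3
Reactants: 4 methyl 2-(4-bromophenoxy)-3-(trimethylsilyloxy)but-2-enoate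
Product: 6 (1Z)-2-(4-bromophenoxy)-1-methoxy-1,3-bis(trimethylsilyloxy)buta-1,3-diene, via lithium dienolate 5 (not isolated)
Conditions: LiN(iPr)2, THF, −78 °C; then Me3SiCl, −78 → 20 °C; filtered under argon, used crude
Reagents that add atoms: chlorotrimethylsilane, C[Si](C)(C)Cl
Why: Kinetic γ-deprotonation of the β-silyloxy enoate to the extended dienolate 5 and O-silylation at the ester oxygen, the standard second stage of 1-alkoxy-1,3-bis(silyloxy)diene synthesis, with the amide base leaving the aryl bromide alone at −78 °C.

Step 4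
Reactants: 7 4-methoxyphenylacetic acid
Product: 8 N-methoxy-2-(4-methoxyphenyl)-N-methylacetamide
Conditions: MeNHOMe·HCl, EDC·HCl, Et3N, CH2Cl2, 0 → 20 °C
Reagents that add atoms: N,O-dimethylhydroxylamine hydrochloride, CNOC.Cl
Why: Carbodiimide-mediated amide coupling gives the N-methoxy-N-methylamide needed for a clean single acylation of an acetylide.

Step 5
Reactants: 8 N-methoxy-2-(4-methoxyphenyl)-N-methylacetamide
Product: 10 1-(4-methoxyphenyl)but-3-yn-2-one, via magnesium hemiaminal chelate 9 (not isolated)
Conditions: HC≡CMgBr, THF, 0 °C; inverse quench into cold 1 M HCl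
Reagents that add atoms: ethynylmagnesium bromide, C#C[Mg]Br
Why: Weinreb ketone synthesis, in which the chelated tetrahedral adduct 9 resists a second addition, the weakly basic acetylide spares the benzylic CH2, and pouring into cold acid protonates the released amine before it can add to the ynone.

Step 6
Reactants: 6 (1Z)-2-(4-bromophenoxy)-1-methoxy-1,3-bis(trimethylsilyloxy)buta-1,3-diene; 10 1-(4-methoxyphenyl)but-3-yn-2-one
Product: 12 1-[3-(4-bromophenoxy)-2,4-dihydroxyphenyl]-2-(4-methoxyphenyl)ethan-1-one, via cyclohexadiene adduct 11 (not isolated)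
Conditions: 6 (1.5 equiv), toluene, argon, 20 → 80 °C; then 1 M HCl, THF, 20 °C
Reagents that add atoms: none
Why: The electron-rich diene 6 and the electron-poor ynone 10 should combine in a normal-electron-demand, markedly asynchronous [4+2] cycloaddition in which the diene CH2 (future C6) bonds first to the unsubstituted alkyne carbon (future C5) and the ketene acetal carbon (future C8a) then bonds to the acyl-bearing alkyne carbon (future C4a), giving the 1,4-cyclohexadiene 11. Dilute acid then cleaves both silyl ethers, the hemiketal at C8a expels methanol, and the resulting cyclohexenedione enolizes irreversibly to the resorcinol ring of 12. The closest known reaction type is the Diels–Alder/aromatization of 1-alkoxy-1,3-bis(silyloxy)buta-1,3-dienes, 2-substituted members included, with alkynyl ketones and propiolates to give 2,4-dihydroxyaryl carbonyl compounds. Ring A is closed as a six-membered carbocycle by intermolecular union of a four-carbon and a two-carbon component, both new bonds arising in one operation, and a stepwise Mukaiyama–Michael addition followed by ring closure would end at the same adduct. No stereocentre reaches the product, since the only one formed (C8a of 11, racemic) is erased on aromatization and the diene geometry is lost with it. The step needs regioselectivity (acyl next to the former ketene acetal carbon), which is secured by the largest HOMO coefficient lying on the CH2 terminus, reinforced by the oxygens on C1 and C3, and the largest LUMO coefficient on the unhindered β-carbon of the terminal ynone, the cross-conjugated 2-aryloxy group being too weak a donor to overturn this.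

Step 7
Reactants: 12 1-[3-(4-bromophenoxy)-2,4-dihydroxyphenyl]-2-(4-methoxyphenyl)ethan-1-one
Product: 14 8-(4-bromophenoxy)-7-hydroxy-3-(4-methoxyphenyl)-4H-chromen-4-one, via enaminone 13 (not isolated)
Conditions: Me2NCH(OMe)2, THF, 65 °C
Reagents that add atoms: N,N-dimethylformamide dimethyl acetal, COC(OC)N(C)C
Why: Formamide-acetal isoflavone synthesis from a 2-hydroxydeoxybenzoin, in which condensation at the doubly activated CH2 gives enaminone 13 and the C8a hydroxyl then attacks its β-carbon with loss of dimethylamine to close ring C, while any O-methylation of the 7-OH by the acetal only anticipates step 8.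

Step 8
Reactants: 14 8-(4-bromophenoxy)-7-hydroxy-3-(4-methoxyphenyl)-4H-chromen-4-one
Product: 15 8-(4-bromophenoxy)-7-methoxy-3-(4-methoxyphenyl)-4H-chromen-4-one
Conditions: MeI, K2CO3, DMF, 20 °C
Reagents that add atoms: iodomethane, CI
Why: Williamson O-methylation of the only remaining, acidic phenol masks it for the two palladium steps with a group that the last step removes together with the other methyl ethers.

Step 9
Reactants: 15 8-(4-bromophenoxy)-7-methoxy-3-(4-methoxyphenyl)-4H-chromen-4-one
Product: 16 7-methoxy-3-(4-methoxyphenyl)-8-[4-(4,4,5,5-tetramethyl-1,3,2-dioxaborolan-2-yl)phenoxy]-4H-chromen-4-one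
Conditions: B2pin2, Pd(dppf)Cl2 (cat.), KOAc, 1,4-dioxane, 90 °C
Reagents that add atoms: bis(pinacolato)diboron, CC1(C)OB(OC1(C)C)B1OC(C)(C)C(C)(C)O1
Why: Miyaura borylation of the aryl bromide (oxidative addition to zerovalent palladium, acetate-assisted transmetalation with B2pin2), with the weak base KOAc leaving the chromone intact.

Step 10
Reactants: 17 2-chlororesorcinol (2-chlorobenzene-1,3-diol)
Product: 18 1-(3-chloro-2,4-dihydroxyphenyl)ethan-1-one
Conditions: AcOH, BF3·OEt2 (solvent), 90 °C; then H2O
Reagents that add atoms: acetic acid, CC(=O)O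
Why: Friedel–Crafts (Nencki-type) C-acylation of the activated resorcinol, in which C4 and C6 are equivalent and are the only free positions activated by both hydroxyls, so a single ketone should form.

Step 11
Reactants: 18 1-(3-chloro-2,4-dihydroxyphenyl)ethan-1-one
Product: 19 1-(3-chloro-2-hydroxy-4-methoxyphenyl)ethan-1-one
Conditions: MeI (1.05 equiv), K2CO3, acetone, 56 °C
Reagents that add atoms: iodomethane, CI
Why: Chemoselective Williamson methylation, since the 2-OH is tied up in a hydrogen bond to the ketone and is far less nucleophilic, so one equivalent of MeI should alkylate the 4-OH only.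

Step 12
Reactants: 19 1-(3-chloro-2-hydroxy-4-methoxyphenyl)ethan-1-one
Product: 21 8-chloro-3-iodo-7-methoxy-4H-chromen-4-one, via enaminone 20 (not isolated)
Conditions: Me2NCH(OMe)2, toluene, 100 °C; evaporation; then I2, CHCl3, 20 °C
Reagents that add atoms: N,N-dimethylformamide dimethyl acetal, COC(OC)N(C)C; iodine, II
Why: Enaminone formation with the formamide acetal followed by iodine-induced cyclization (α-iodination, attack of the phenol on the iminium carbon, loss of dimethylamine), the standard preparation of 3-iodochromones.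

Step 13
Reactants: 16 7-methoxy-3-(4-methoxyphenyl)-8-[4-(4,4,5,5-tetramethyl-1,3,2-dioxaborolan-2-yl)phenoxy]-4H-chromen-4-one; 21 8-chloro-3-iodo-7-methoxy-4H-chromen-4-one
Product: 22 8-chloro-7-methoxy-3-(4-{[7-methoxy-3-(4-methoxyphenyl)-4-oxo-4H-chromen-8-yl]oxy}phenyl)-4H-chromen-4-one
Conditions: Pd(dppf)Cl2 (cat.), K2CO3, 1,4-dioxane/H2O, 70 °C
Reagents that add atoms: none
Why: Suzuki–Miyaura coupling, the established way to isoflavones from 3-iodochromones, in which the C–I bond undergoes oxidative addition far faster than the aryl C–Cl bond with this catalyst, so the chlorine should stay.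

Step 14
Reactants: 22 8-chloro-7-methoxy-3-(4-{[7-methoxy-3-(4-methoxyphenyl)-4-oxo-4H-chromen-8-yl]oxy}phenyl)-4H-chromen-4-one
Product: 23 bisoflavolin J, 8-chloro-7-hydroxy-3-(4-{[7-hydroxy-3-(4-hydroxyphenyl)-4-oxo-4H-chromen-8-yl]oxy}phenyl)-4H-chromen-4-one
Conditions: BBr3 (excess), CH2Cl2, −78 → 20 °C; then H2O
Reagents that add atoms: none
Why: Lewis-acid cleavage of the three aryl methyl ethers by BBr3 (bromide attacks the methyl carbon), while the diaryl ether, the aryl chloride and the chromone rings offer no alkyl–oxygen bond and should survive.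

Compound list
1 | methyl 2-chloro-3-oxobutanoate (racemic) | COC(=O)C(Cl)C(C)=O | starting material
2 | 4-bromophenol | Oc1ccc(Br)cc1 | starting material
3 | methyl 2-(4-bromophenoxy)-3-oxobutanoate (racemic) | COC(=O)C(Oc1ccc(Br)cc1)C(C)=O | intermediate
4 | methyl 2-(4-bromophenoxy)-3-(trimethylsilyloxy)but-2-enoate (E/Z mixture) | COC(=O)C(Oc1ccc(Br)cc1)=C(C)O[Si](C)(C)C | intermediate
5 | lithium 2-(4-bromophenoxy)-1-methoxy-3-(trimethylsilyloxy)buta-1,3-dien-1-olate | CO/C([O-])=C(/Oc1ccc(Br)cc1)C(=C)O[Si](C)(C)C.[Li+] | intermediate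
6 | (1Z)-2-(4-bromophenoxy)-1-methoxy-1,3-bis(trimethylsilyloxy)buta-1,3-diene | CO/C(O[Si](C)(C)C)=C(/Oc1ccc(Br)cc1)C(=C)O[Si](C)(C)C | intermediate
7 | 4-methoxyphenylacetic acid | COc1ccc(CC(=O)O)cc1 | starting material
8 | N-methoxy-2-(4-methoxyphenyl)-N-methylacetamide | COc1ccc(CC(=O)N(C)OC)cc1 | intermediate
9 | bromomagnesium 3-[methoxy(methyl)amino]-4-(4-methoxyphenyl)but-1-yn-3-olate (racemic chelate) | C#CC(Cc1ccc(OC)cc1)(O[Mg]Br)N(C)OC | intermediate
10 | 1-(4-methoxyphenyl)but-3-yn-2-one | C#CC(=O)Cc1ccc(OC)cc1 | intermediate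
11 | 1-[5-(4-bromophenoxy)-6-methoxy-4,6-bis(trimethylsilyloxy)cyclohexa-1,4-dien-1-yl]-2-(4-methoxyphenyl)ethan-1-one (racemic) | COc1ccc(CC(=O)C2=CCC(O[Si](C)(C)C)=C(Oc3ccc(Br)cc3)C2(OC)O[Si](C)(C)C)cc1 | intermediate
12 | 1-[3-(4-bromophenoxy)-2,4-dihydroxyphenyl]-2-(4-methoxyphenyl)ethan-1-one | COc1ccc(CC(=O)c2ccc(O)c(Oc3ccc(Br)cc3)c2O)cc1 | intermediate
13 | 1-[3-(4-bromophenoxy)-2,4-dihydroxyphenyl]-3-(dimethylamino)-2-(4-methoxyphenyl)prop-2-en-1-one (geometry open) | CN(C)C=C(c1ccc(OC)cc1)C(=O)c1ccc(O)c(Oc2ccc(Br)cc2)c1O | intermediate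
14 | 8-(4-bromophenoxy)-7-hydroxy-3-(4-methoxyphenyl)-4H-chromen-4-one | O=c1c(-c2ccc(OC)cc2)coc2c(Oc3ccc(Br)cc3)c(O)ccc12 | intermediate
15 | 8-(4-bromophenoxy)-7-methoxy-3-(4-methoxyphenyl)-4H-chromen-4-one | O=c1c(-c2ccc(OC)cc2)coc2c(Oc3ccc(Br)cc3)c(OC)ccc12 | intermediate
16 | 7-methoxy-3-(4-methoxyphenyl)-8-[4-(4,4,5,5-tetramethyl-1,3,2-dioxaborolan-2-yl)phenoxy]-4H-chromen-4-one | O=c1c(-c2ccc(OC)cc2)coc2c(Oc3ccc(B4OC(C)(C)C(C)(C)O4)cc3)c(OC)ccc12 | intermediate
17 | 2-chlororesorcinol | Oc1cccc(O)c1Cl | starting material
18 | 1-(3-chloro-2,4-dihydroxyphenyl)ethan-1-one | CC(=O)c1ccc(O)c(Cl)c1O | intermediate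
19 | 1-(3-chloro-2-hydroxy-4-methoxyphenyl)ethan-1-one | CC(=O)c1ccc(OC)c(Cl)c1O | intermediate
20 | (E)-1-(3-chloro-2-hydroxy-4-methoxyphenyl)-3-(dimethylamino)prop-2-en-1-one | CN(C)/C=C/C(=O)c1ccc(OC)c(Cl)c1O | intermediate
21 | 8-chloro-3-iodo-7-methoxy-4H-chromen-4-one | O=c1c(I)coc2c(Cl)c(OC)ccc12 | intermediate
22 | 8-chloro-7-methoxy-3-(4-{[7-methoxy-3-(4-methoxyphenyl)-4-oxo-4H-chromen-8-yl]oxy}phenyl)-4H-chromen-4-one | O=c1c(-c2ccc(Oc3c(OC)ccc4c(=O)c(-c5ccc(OC)cc5)coc34)cc2)coc2c(Cl)c(OC)ccc12 | intermediate
23 | bisoflavolin J | O=c1c(-c2ccc(Oc3c(O)ccc4c(=O)c(-c5ccc(O)cc5)coc34)cc2)coc2c(Cl)c(O)ccc12 | target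

Total step count: 14.
Longest linear sequence: 9 steps (1, 2, 3, 6, 7, 8, 9, 13, 14).

Steps most likely to fail

1. Step 6.
- What may go wrong: the cycloaddition may be outpaced by protodesilylation of the moisture-sensitive diene, by oligomerization of the terminal ynone, or by silyl transfer to its enolizable CH2. The 2-aryloxy group may erode the regioselectivity. Aromatization may run in part through loss of silanol instead of methanol.
- Fallback, setting out from 7 and coming back at 12: ring A is taken from an existing arene. Chan–Lam coupling of purchased 2,6-dimethoxyphenol with 4-bromophenylboronic acid (Cu(OAc)2, pyridine, 4 Å molecular sieves, CH2Cl2, air) should give 2-(4-bromophenoxy)-1,3-dimethoxybenzene F1. BBr3 in CH2Cl2 should free 2-(4-bromophenoxy)benzene-1,3-diol F2. Friedel–Crafts acylation of F2 with acid 7 in BF3·OEt2 at 85 °C goes ortho to one hydroxyl and para to the other on the far more activated ring, and should give 12.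

2. Step 5.
- What may go wrong: conjugate addition of the liberated amine to the ynone during the quench, enolization of the amide by the Grignard reagent, and base-induced oligomerization of the product may lower the throughput.
- Fallback, setting out from 8 and coming back at 10: a redox route replaces acyl substitution. Reduction of 8 with iBu2AlH (THF, −78 °C) should give (4-methoxyphenyl)acetaldehyde F3. Addition of HC≡CMgBr (THF, −78 → 0 °C) should give racemic 1-(4-methoxyphenyl)but-3-yn-2-ol F4. Oxidation with Dess–Martin periodinane (NaHCO3, CH2Cl2, 0 °C) should give 10 under neutral, amine-free conditions.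

3. Step 1.
- What may go wrong: retro-Claisen deacetylation of the product and self-condensation of the chloro keto ester under the basic conditions may compete with the displacement.
- Fallback, setting out from 2 and coming back at 3: the C–O bond is made by carbenoid insertion. Regitz diazo transfer onto purchased methyl acetoacetate (4-acetamidobenzenesulfonyl azide, Et3N, MeCN) should give methyl 2-diazo-3-oxobutanoate F5. Rh2(OAc)4-catalysed O–H insertion into 2 (CH2Cl2, 40 °C) should give 3 without any base.

Further compounds
F1 | step 6 | 2-(4-bromophenoxy)-1,3-dimethoxybenzene | COc1cccc(OC)c1Oc1ccc(Br)cc1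
F2 | step 6 | 2-(4-bromophenoxy)benzene-1,3-diol | Oc1cccc(O)c1Oc1ccc(Br)cc1
F3 | step 5 | (4-methoxyphenyl)acetaldehyde | COc1ccc(CC=O)cc1
F4 | step 5 | 1-(4-methoxyphenyl)but-3-yn-2-ol (racemic) | C#CC(O)Cc1ccc(OC)cc1
F5 | step 1 | methyl 2-diazo-3-oxobutanoate | COC(=O)C(=[N+]=[N-])C(C)=O
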